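## The problem

The target 21, (5S,6S,10S,13S)-6β,13-dihydroxy-7-oxolabd-8-en-15,16-olide (labdane numbering: decalin C1–C10, C17 on C8, C18 and C19 on C4, C20 on C10, side chain C11–C16 with C15 the lactone carbonyl and C16 the OCH2), is a trans-fused 4,4,10-trimethyldecalin whose ring B is a fully substituted enone (C7=O, C8=C9) joined through the C11–C12 tether to a 3-hydroxy-γ-butyrolactone. C5 and C10 form the ring fusion and can be taken from the chiral pool. They control C6 in one sense only: the β-face of C6 lies under the axial methyl groups C19 and C20, so external reagents reach C6 from the α-face. The 6β-hydroxyl is therefore the hindered epimer, and it can be reached only if the oxygen is on C6 first and the C6–H bond is made last, from the α-face. C13 is a quaternary carbinol four bonds from the nearest ring stereocentre and can only be set by a reagent or catalyst. The fragile groups are the β-hydroxy lactone (base opens it, dehydrates it to a butenolide or cleaves it by retro-aldol) and the α-ketol next to C5–H (base epimerises C6, over-oxidation gives a diosphenol that erases C5), so both should appear late. The feature that makes the key step possible is that C14 and C16 are both CH2 groups on C13, one bound to the ring oxygen and one to C15. Removing C15 as carbon monoxide leaves a 3-substituted oxetan-3-ol in which C13 is not stereogenic, so inserting CO into one of two diastereotopic CH2–O bonds creates the lactone ring, C15 and the C13 configuration together.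

## Retrosynthesis

**21 from 20.** No skeletal bond is cut; the C7 carbonyl of 21 is traced back to the allylic 7β-alcohol of triol 20. This keeps the enone and the α-ketol out of the carbonylation and the desilylation. Of the three hydroxyls of 20 only the one at C7 is allylic, so the forward step asks for a chemoselective allylic oxidation under neutral conditions.

**20 from 19.** Three Si–O bonds are cut, leading to the tris(triethylsilyl) ether 19. The silyl groups mask every hydroxyl during the key step, and the one on O13 also serves as the steric label the catalyst reads. Their removal must avoid alkoxide formation next to the lactone.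

**19 from 17 and 18 (key disconnection).** The C14–C15 and C15–O16 bonds are cut, giving the 3-silyloxyoxetane 17 and carbon monoxide 18. The neighbouring cuts (acetate aldol onto a C13 ketone, or dihydroxylation of a 1,1-disubstituted alkene) each build C13 against no substrate bias and need separate steps for the ring. This cut makes ring, carbonyl carbon and stereocentre in one catalytic step, and 17 has one carbon and one stereocentre fewer than 19. The forward reaction must open only the pro-R CH2–O bond of the oxetane.

**17 from 16, 15, 14 and 12, back to 10.** The C6–O bond is traced back so that the C6–H bond is formed last. Silyl ether 17 comes from the 6β-alcohol 16, and 16 from the 6-ketone 15 by α-face hydride addition. Ketone 15 comes from enone 10 by a 1,2-carbonyl transposition that keeps the C7 oxygen: kinetic silyl dienol ether 12, hydroboration–oxidation to the 6α-alcohol 14 (oxygen on C6, hydrogen on C7, O7 still silylated), then oxidation. Direct α'-hydroxylation of 10 would be shorter but puts the oxygen on the α-face; inversion would then need SN2 attack through the blocked β-face or a detour through a C6/C7 dicarbonyl stage that enolises toward C5. The forward steps ask for regioselective enolisation, face-selective borane addition and face-selective reduction, all governed by the same two axial methyl groups.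

**10 from 9, and 9 from 8.** The C7–O bond is cut by allylic oxidation of the C8=C9 alkene of silyl ether 9, a standard operation on labd-8-enes. The tertiary silyl ether is made from oxetanol 8 before this oxidation, so that the later enolate chemistry meets no free hydroxyl.

**8 from 5 and 6.** The C12–C13 bond is cut between a C12 nucleophile, alkyllithium 7 made from iodide 5, and oxetan-3-one 6. The ketone brings C13, C14, C16 and both C–O bonds as one symmetric commercial unit, which is why C13 needs no control at this stage.

**5 from 4, 3 and 1.** (+)-Sclareolide 1 supplies C5, C10 and all sixteen carbons of the decalin with C11 and C12. Its C8–O bond and C9–H are traded for the C8=C9 alkene in ester 3 (through acid 2), and the former lactone carbonyl C12 is reduced to alcohol 4 and converted to iodide 5.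

## Roads not taken

Alternative 1: The cut runs through C4–C5, C9–C10 and C8–O and leads back to the acyclic ketone (5E,9E)-farnesylacetone A1. In the forward direction a chiral Brønsted acid activated by a Lewis acid protonates the terminal alkene of A1, the polyene folds chair–chair, and the ketone oxygen traps the C8 cation to give sclareol oxide A2. Its merits are real: two carbocycles and the C5/C10 relationship form in one step from the achiral chain A1, either enantiomer is available, and the route is independent of any natural source. In these respects it is better than the chosen plan. Its weak points for this target lie in what A2 lacks. A2 has oxygen on C8 instead of the C8=C9 alkene, C13 is an enol ether carbon with a methyl where C16 must carry oxygen, and C14 and C15 are missing. The full ring-B oxidation is still needed, and C13 would be built afterwards without control. In comparison, the cyclisation of A1 spends its selectivity on C5 and C10, which 1 supplies at full enantiopurity. The chosen plan spends its one demanding step on C13, the centre no starting material provides, but it depends on an unprecedented catalytic reaction.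

Alternative 2: The cut runs through C1–C10 and C4–C5 and leads back to 2,6-dimethyl-1,4-benzoquinone A3 as ring B. In the forward direction 4-methylpenta-1,3-diene A4 adds to the methyl-bearing double bond of A3 under a chiral cationic boron Lewis acid to give the cis-fused adduct A5. Ring B arrives with C17, C20 and carbonyls at C6 and C9. The C6 ketone of A5 is exactly the function from which α-face reduction gives the 6β-alcohol. The chosen route needs four steps to create that ketone, so here the alternative is better. The C9 carbonyl could take the side chain by addition and allylic transposition. The weak points are several. A4 is a reluctant diene because its cis-methyl disfavours the s-cis conformer, and it must bond its fully substituted terminus to C5 of A3. A5 is cis-fused and needs epimerisation at C5, it carries an extra C2=C3 alkene, and its two ketones must be differentiated before a nucleophile adds to the neopentyl C9 carbonyl. C13 is again left open. In comparison, this road is convergent and quick in ring B but uncertain in its cycloaddition and longer overall. The chosen plan has a dependable decalin and accepts a longer ring-B sequence.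

Alternative 3: The cut runs through C5=C6. In the forward direction base forms the C6 enolate of the side-chain ketone in cyclohexanone A6, 6-[4-(methoxymethoxy)-3-oxobutyl]-2,2,6-trimethylcyclohexanone, which adds to the ring carbonyl and dehydrates to the bicyclic 6-alkoxy enone A7. A7 carries the C6 oxygen on an sp2 carbon, and cis-hydrogenation of C5=C6 from the α-face would set C5 and the 6β-oxygen at once, which is more direct for C6 than the chosen plan. The weak points are in the ring closure and in what is missing. The ring carbonyl of A6 lies between two quaternary carbons, so the aldol addition is slow and reversible, and dehydration gives a strained tetrasubstituted alkene. The C10 quaternary centre of A6 must first be made enantioselectively. A7 lacks C17, the C8=C9 alkene and the whole side chain, the hydrogenation of its tetrasubstituted enol ether is itself demanding, and C13 is untouched. In comparison, this road needs many more steps before the point where the chosen plan starts, with its main risk in the ring-forming step. The chosen plan concentrates its risk in one late catalytic step for which a fallback exists.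

Key step: step 12

Assumption: the sense of induction of the chiral chromium–salen cation on an oxetane cannot be predicted from existing data, so the ligand enantiomer is to be matched by experiment; both enantiomers are accessible.

## Route

Step 1
Reactants: 1 (+)-sclareolide
Product: 3 methyl (5S,10S)-13,14,15,16-tetranorlabd-8-en-12-oate, via tetranorlabd-8-en-12-oic acid 2 (not isolated)
Conditions: conc. H2SO4, MeOH, reflux
Reagents that add atoms: methanol, CO
Why: Acid-promoted alkyl–oxygen cleavage of the tertiary lactone (E1) followed by Fischer esterification; under equilibrating acid the alkene should settle mainly in the tetrasubstituted C8=C9 position, which deliberately erases C8 and C9 and leaves C5 and C10 untouched; minor positional isomers are removed on AgNO3-impregnated silica.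

Step 2
Reactants: 3 methyl (5S,10S)-13,14,15,16-tetranorlabd-8-en-12-oate
Product: 4 (5S,10S)-13,14,15,16-tetranorlabd-8-en-12-ol
Conditions: LiAlH4, THF, 0 °C
Reagents that add atoms: none
Why: Hydride reduction of the ester to the primary alcohol; the isolated tetrasubstituted alkene is inert.

Step 3
Reactants: 4 (5S,10S)-13,14,15,16-tetranorlabd-8-en-12-ol
Product: 5 (5S,10S)-12-iodo-13,14,15,16-tetranorlabd-8-ene
Conditions: I2, PPh3, imidazole, CH2Cl2, 0 °C → rt
Reagents that add atoms: iodine, II
Why: Appel-type iodination through the alkoxyphosphonium salt, with SN2 displacement at the unhindered primary carbon.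

Step 4
Reactants: 5 (5S,10S)-12-iodo-13,14,15,16-tetranorlabd-8-ene; 6 oxetan-3-one
Product: 8 3-[(5S,10S)-13,14,15,16-tetranorlabd-8-en-12-yl]oxetan-3-ol, via C12 alkyllithium 7 (not isolated)
Conditions: t-BuLi (2 equiv), Et2O/pentane, −78 °C; then 6, −78 → 0 °C; H2O
Reagents that add atoms: none
Why: Lithium–iodine exchange gives the primary alkyllithium, whose 1,2-addition to the strained ketone forms the C12–C13 bond; C13 is not yet stereogenic because its two ring CH2 groups are identical.

Step 5
Reactants: 8 3-[(5S,10S)-13,14,15,16-tetranorlabd-8-en-12-yl]oxetan-3-ol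
Product: 9 3-[(5S,10S)-13,14,15,16-tetranorlabd-8-en-12-yl]-3-(triethylsilyloxy)oxetane
Conditions: Et3SiOTf, 2,6-lutidine, CH2Cl2, −78 °C
Reagents that add atoms: triethylsilyl trifluoromethanesulfonate, CC[Si](CC)(CC)OS(=O)(=O)C(F)(F)F
Why: Silyl triflate silylation of the tertiary alcohol with a hindered pyridine base; the low temperature and the base keep the oxetane from Lewis-acid opening.

Step 6
Reactants: 9 3-[(5S,10S)-13,14,15,16-tetranorlabd-8-en-12-yl]-3-(triethylsilyloxy)oxetane
Product: 10 (5S,10S)-12-[3-(triethylsilyloxy)oxetan-3-yl]-13,14,15,16-tetranorlabd-8-en-7-one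
Conditions: CrO3, 3,5-dimethylpyrazole, CH2Cl2, −20 °C
Reagents that add atoms: chromium trioxide, O=[Cr](=O)=O
Why: Allylic oxidation with the CrO3–3,5-dimethylpyrazole complex (hexavalent chromium), the standard route from labd-8-enes and drim-8-enes to their 7-ketones; the ring methylene C7 should be attacked in preference to the side-chain methylene C11 and the C17 methyl.

Step 7
Reactants: 10 (5S,10S)-12-[3-(triethylsilyloxy)oxetan-3-yl]-13,14,15,16-tetranorlabd-8-en-7-one
Product: 12 (5S,10S)-7-(triethylsilyloxy)-12-[3-(triethylsilyloxy)oxetan-3-yl]-13,14,15,16-tetranorlabda-6,8-diene, via lithium dienolate 11 (not isolated)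
Conditions: LiN(iPr)2, THF, −78 °C; then Et3SiCl, Et3N, −78 → 0 °C
Reagents that add atoms: chlorotriethylsilane, CC[Si](Cl)(CC)CC
Why: Kinetic deprotonation at the only α' position (C6) gives the cross-conjugated lithium dienolate, which is trapped on oxygen as the silyl dienol ether; the γ protons at C11 are removed more slowly under these conditions.

Step 8
Reactants: 12 (5S,10S)-7-(triethylsilyloxy)-12-[3-(triethylsilyloxy)oxetan-3-yl]-13,14,15,16-tetranorlabda-6,8-diene
Product: 14 (5S,6R,7R,10S)-7β-(triethylsilyloxy)-12-[3-(triethylsilyloxy)oxetan-3-yl]-13,14,15,16-tetranorlabd-8-en-6α-ol, via 6α-alkylborane 13 (not isolated)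
Conditions: BH3·SMe2, THF, 0 °C → rt; then 30% H2O2, aq NaOH, 0 °C
Reagents that add atoms: hydrogen peroxide, OO
Why: Hydroboration–oxidation of a silyl enol ether: boron adds to C6 (β to oxygen, less substituted) and hydrogen to C7 from the open α-face, so oxidation with retention leaves the C6 hydroxyl α and the C7 silyloxy group β; the tetrasubstituted C8=C9 alkene reacts far more slowly, and both new centres are temporary.

Step 9
Reactants: 14 (5S,6R,7R,10S)-7β-(triethylsilyloxy)-12-[3-(triethylsilyloxy)oxetan-3-yl]-13,14,15,16-tetranorlabd-8-en-6α-ol
Product: 15 (5S,7R,10S)-7β-(triethylsilyloxy)-12-[3-(triethylsilyloxy)oxetan-3-yl]-13,14,15,16-tetranorlabd-8-en-6-one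
Conditions: Dess–Martin periodinane, NaHCO3, CH2Cl2, 0 °C → rt
Reagents that add atoms: none
Why: Dess–Martin oxidation of the secondary alcohol under buffered, non-enolising conditions gives the β,γ-unsaturated 6-ketone; the trans ring fusion is the stable arrangement at C5.

Step 10
Reactants: 15 (5S,7R,10S)-7β-(triethylsilyloxy)-12-[3-(triethylsilyloxy)oxetan-3-yl]-13,14,15,16-tetranorlabd-8-en-6-one
Product: 16 (5S,6S,7R,10S)-7β-(triethylsilyloxy)-12-[3-(triethylsilyloxy)oxetan-3-yl]-13,14,15,16-tetranorlabd-8-en-6β-ol
Conditions: NaBH4, CeCl3·7H2O, MeOH/THF, −20 °C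
Reagents that add atoms: none
Why: Luche-type carbonyl reduction; the β-face of C6 is screened by the syn-axial methyl groups C19 and C20, so hydride should enter from the α-face and leave the hydroxyl β (axial), which sets C6 as S; the cerium salt speeds the addition and suppresses enolisation toward C5 and C7.

Step 11
Reactants: 16 (5S,6S,7R,10S)-7β-(triethylsilyloxy)-12-[3-(triethylsilyloxy)oxetan-3-yl]-13,14,15,16-tetranorlabd-8-en-6β-ol
Product: 17 (5S,6S,7R,10S)-6β,7β-bis(triethylsilyloxy)-12-[3-(triethylsilyloxy)oxetan-3-yl]-13,14,15,16-tetranorlabd-8-ene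
Conditions: Et3SiOTf, 2,6-lutidine, CH2Cl2, −78 → −20 °C
Reagents that add atoms: triethylsilyl trifluoromethanesulfonate, CC[Si](CC)(CC)OS(=O)(=O)C(F)(F)F
Why: Silyl triflate silylation of the hindered axial alcohol; any product of 1,2-silyl migration between O6 and O7 from step 10 converges on the same bis-silyl ether.

Step 12
Reactants: 17 (5S,6S,7R,10S)-6β,7β-bis(triethylsilyloxy)-12-[3-(triethylsilyloxy)oxetan-3-yl]-13,14,15,16-tetranorlabd-8-ene; 18 carbon monoxide
Product: 19 (5S,6S,7R,10S,13S)-6β,7β,13-tris(triethylsilyloxy)labd-8-en-15,16-olide
Conditions: [(salcy)Cr(THF)2][Co(CO)4] (5 mol%; salcy = N,N'-bis(3,5-di-tert-butylsalicylidene)-trans-1,2-cyclohexanediamine dianion, enantiomer matched for pro-R opening), CO (60 bar), 1,2-dimethoxyethane, 70 °C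
Reagents that add atoms: none
Why: Proposed new method: the cationic trivalent chromium centre coordinates the oxetane oxygen of 17 and the tetracarbonylcobaltate counter-ion opens one activated CH2–O bond by SN2 attack from the rear, giving a chromium alkoxide at O16 and an alkylcobalt tetracarbonyl at C14; migratory insertion and uptake of 18 give the acylcobalt species (new C14–C15 bond), and the chromium-bound alkoxide then attacks the acyl carbon to form C15–O16, releasing the lactone and regenerating the ion pair. The nearest known reaction types are the ring-expanding carbonylation of oxetanes to γ-butyrolactones and the enantioselective carbonylative desymmetrisation of meso-epoxides to β-lactones, both by Lewis acid–[Co(CO)4]− ion pairs, and the catalytic enantioselective opening of 3,3-disubstituted oxetanes; what is new is their combination on a prochiral oxetane. The five-membered lactone closes by 5-exo-trig acyl substitution. No bond to C13 is made or broken: C13 becomes stereogenic because only one of its two diastereotopic CH2–O arms is opened, and its S configuration is controlled solely by the chiral salcy ligand on chromium, which must direct cobaltate to the pro-R methylene (the one that becomes C14); the decalin stereocentres are four bonds away and give no useful bias. The selectivity needed is therefore diastereotopic-group selection, and the substrate helps only by offering the catalyst two clearly different substituents on C13, the bulky triethylsilyloxy group and the unbranched CH2CH2 tether. The strain of the four-membered ring supplies the driving force for C–O cleavage, high CO pressure should keep insertion faster than β-silyloxy elimination from the alkylcobalt intermediate, and the silyl ethers and the tetrasubstituted alkene are inert to both catalyst components.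

Step 13
Reactants: 19 (5S,6S,7R,10S,13S)-6β,7β,13-tris(triethylsilyloxy)labd-8-en-15,16-olide
Product: 20 (5S,6S,7R,10S,13S)-6β,7β,13-trihydroxylabd-8-en-15,16-olide
Conditions: HF·pyridine, pyridine, THF, 0 °C → rt
Reagents that add atoms: none
Why: Fluoride cleavage of the three Si–O bonds under buffered acidic conditions, which avoids alkoxide formation and so β-elimination or retro-aldol opening of the β-hydroxy lactone.

Step 14
Reactants: 20 (5S,6S,7R,10S,13S)-6β,7β,13-trihydroxylabd-8-en-15,16-olide
Product: 21 (5S,6S,10S,13S)-6β,13-dihydroxy-7-oxolabd-8-en-15,16-olide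
Conditions: activated MnO2, CH2Cl2, rt
Reagents that add atoms: none
Why: Chemoselective MnO2 oxidation of the allylic C7 alcohol; the saturated axial 6β-hydroxyl and the tertiary 13-hydroxyl should not be oxidised, and the neutral conditions leave C5, C6 and the lactone undisturbed.

## Compound list

Names use the labdane numbering given above.

1 | (+)-sclareolide, (3aR,5aS,9aS,9bR)-3a,6,6,9a-tetramethyldecahydronaphtho[2,1-b]furan-2(1H)-one | C[C@]12CCCC(C)(C)[C@@H]1CC[C@@]1(C)OC(=O)C[C@@H]12 | starting material
2 | (5S,10S)-13,14,15,16-tetranorlabd-8-en-12-oic acid (C8=C9 alkene, CH2CO2H on C9; formed in the flask, not isolated) | CC1=C(CC(=O)O)[C@@]2(C)CCCC(C)(C)[C@@H]2CC1 | intermediate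
3 | methyl (5S,10S)-13,14,15,16-tetranorlabd-8-en-12-oate | CC1=C(CC(=O)OC)[C@@]2(C)CCCC(C)(C)[C@@H]2CC1 | intermediate
4 | (5S,10S)-13,14,15,16-tetranorlabd-8-en-12-ol | CC1=C(CCO)[C@@]2(C)CCCC(C)(C)[C@@H]2CC1 | intermediate
5 | (5S,10S)-12-iodo-13,14,15,16-tetranorlabd-8-ene | CC1=C(CCI)[C@@]2(C)CCCC(C)(C)[C@@H]2CC1 | intermediate
6 | oxetan-3-one | O=C1COC1 | starting material
7 | (5S,10S)-12-lithio-13,14,15,16-tetranorlabd-8-ene (formed in the flask, not isolated) | CC1=C(CC[Li])[C@@]2(C)CCCC(C)(C)[C@@H]2CC1 | intermediate
8 | 3-[(5S,10S)-13,14,15,16-tetranorlabd-8-en-12-yl]oxetan-3-ol (oxetane C3 is C13) | CC1=C(CCC2(O)COC2)[C@@]2(C)CCCC(C)(C)[C@@H]2CC1 | intermediate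
9 | 3-[(5S,10S)-13,14,15,16-tetranorlabd-8-en-12-yl]-3-(triethylsilyloxy)oxetane | CC1=C(CCC2(O[Si](CC)(CC)CC)COC2)[C@@]2(C)CCCC(C)(C)[C@@H]2CC1 | intermediate
10 | (5S,10S)-12-[3-(triethylsilyloxy)oxetan-3-yl]-13,14,15,16-tetranorlabd-8-en-7-one | CC1=C(CCC2(O[Si](CC)(CC)CC)COC2)[C@@]2(C)CCCC(C)(C)[C@@H]2CC1=O | intermediate
11 | lithium (5S,10S)-12-[3-(triethylsilyloxy)oxetan-3-yl]-13,14,15,16-tetranorlabda-6,8-dien-7-olate (formed in the flask, not isolated) | CC1=C(CCC2(O[Si](CC)(CC)CC)COC2)[C@@]2(C)CCCC(C)(C)[C@@H]2C=C1O[Li] | intermediate
12 | (5S,10S)-7-(triethylsilyloxy)-12-[3-(triethylsilyloxy)oxetan-3-yl]-13,14,15,16-tetranorlabda-6,8-diene | CC1=C(CCC2(O[Si](CC)(CC)CC)COC2)[C@@]2(C)CCCC(C)(C)[C@@H]2C=C1O[Si](CC)(CC)CC | intermediate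
13 | 7β-(triethylsilyloxy)-12-[3-(triethylsilyloxy)oxetan-3-yl]-13,14,15,16-tetranorlabd-8-en-6α-ylborane (BH2 on C6, α; formed in the flask, not isolated) | CC1=C(CCC2(O[Si](CC)(CC)CC)COC2)[C@@]2(C)CCCC(C)(C)[C@@H]2[C@@H](B)[C@@H]1O[Si](CC)(CC)CC | intermediate
14 | (5S,6R,7R,10S)-7β-(triethylsilyloxy)-12-[3-(triethylsilyloxy)oxetan-3-yl]-13,14,15,16-tetranorlabd-8-en-6α-ol | CC1=C(CCC2(O[Si](CC)(CC)CC)COC2)[C@@]2(C)CCCC(C)(C)[C@@H]2[C@@H](O)[C@@H]1O[Si](CC)(CC)CC | intermediate
15 | (5S,7R,10S)-7β-(triethylsilyloxy)-12-[3-(triethylsilyloxy)oxetan-3-yl]-13,14,15,16-tetranorlabd-8-en-6-one | CC1=C(CCC2(O[Si](CC)(CC)CC)COC2)[C@@]2(C)CCCC(C)(C)[C@@H]2C(=O)[C@@H]1O[Si](CC)(CC)CC | intermediate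
16 | (5S,6S,7R,10S)-7β-(triethylsilyloxy)-12-[3-(triethylsilyloxy)oxetan-3-yl]-13,14,15,16-tetranorlabd-8-en-6β-ol | CC1=C(CCC2(O[Si](CC)(CC)CC)COC2)[C@@]2(C)CCCC(C)(C)[C@@H]2[C@H](O)[C@@H]1O[Si](CC)(CC)CC | intermediate
17 | (5S,6S,7R,10S)-6β,7β-bis(triethylsilyloxy)-12-[3-(triethylsilyloxy)oxetan-3-yl]-13,14,15,16-tetranorlabd-8-ene | CC1=C(CCC2(O[Si](CC)(CC)CC)COC2)[C@@]2(C)CCCC(C)(C)[C@@H]2[C@H](O[Si](CC)(CC)CC)[C@@H]1O[Si](CC)(CC)CC | intermediate
18 | carbon monoxide | [C-]#[O+] | starting material
19 | (5S,6S,7R,10S,13S)-6β,7β,13-tris(triethylsilyloxy)labd-8-en-15,16-olide | CC1=C(CC[C@@]2(O[Si](CC)(CC)CC)COC(=O)C2)[C@@]2(C)CCCC(C)(C)[C@@H]2[C@H](O[Si](CC)(CC)CC)[C@@H]1O[Si](CC)(CC)CC | intermediate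
20 | (5S,6S,7R,10S,13S)-6β,7β,13-trihydroxylabd-8-en-15,16-olide | CC1=C(CC[C@@]2(O)COC(=O)C2)[C@@]2(C)CCCC(C)(C)[C@@H]2[C@H](O)[C@@H]1O | intermediate
21 | (5S,6S,10S,13S)-6β,13-dihydroxy-7-oxolabd-8-en-15,16-olide | CC1=C(CC[C@@]2(O)COC(=O)C2)[C@@]2(C)CCCC(C)(C)[C@@H]2[C@H](O)C1=O | target

## Step count and least certain steps

Total: 14 steps. Longest linear sequence: 14 steps from 1 (6 and 18 enter in single steps).

**Step 12 (key step, proposed new method).** Several things may go wrong. SN2 attack of cobaltate at a CH2 next to a quaternary carbon may be slow, so that the reaction stalls. The oxetane may oligomerise by cationic ring opening. β-Silyloxy elimination from the alkylcobalt intermediate may outrun CO insertion. The two diastereotopic CH2–O bonds may be poorly discriminated, which would give the C13 epimer as well. The fallback uses known chemistry and runs from 17 back to 19. The oxetane is opened diastereoselectively with Me3SiBr under a chiral squaramide hydrogen-bond donor, a known desymmetrisation of 3,3-disubstituted oxetanes, to give the C14 bromide C16 trimethylsilyl ether F1. Brief acid-catalysed methanolysis removes only the primary trimethylsilyl group and gives the bromohydrin F2. Palladium-catalysed carbonylative lactonisation of the primary bromide (PdCl2(PPh3)2 with the N-heterocyclic carbene 1,3-dimesitylimidazol-2-ylidene, CO, i-Pr2NEt) then closes the lactone to 19. Its oxidative addition runs through an alkyl radical and is not slowed by the neopentyl position.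

**Step 1.** Equilibration of the alkene may be incomplete, leaving the C7=C8 and C8=C17 positional isomers, which co-elute and would give regioisomeric enones later. The fallback is regiospecific and runs from 1 back to 4. α,β-Dehydrogenation of the lactone through its lithium enolate (N-tert-butylbenzenesulfinimidoyl chloride) gives 9(11)-dehydrosclareolide F3. SmI2 in THF/MeOH cleaves the now allylic C8–O bond reductively, and α-protonation of the resulting dienolate gives acid 2 with the alkene fixed at C8=C9. LiAlH4 reduces 2 directly to 4.

**Step 8 (with step 7).** Competing γ-deprotonation in step 7, borane addition to the wrong alkene, or elimination of the β-silyloxy borane before oxidation may intervene. The fallback needs neither a kinetic enolate nor a borane and runs from 10 back to 14. α'-Acetoxylation of the enone with Mn(OAc)3 in hot benzene gives the 6α-acetoxy enone F4. LiAlH4 reduces ketone and acetate, with axial hydride delivery at C7 from the α-face, to the 6α,7β-diol F5. The allylic 7-hydroxyl is then silylated selectively (Et3SiCl, imidazole, low temperature), because the 6α-hydroxyl lies in the peri region of the 4α-methyl group, giving 14.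

**Step 14.** The new α-ketol may be over-oxidised toward the diosphenol with loss of C5 and C6, the cis-6,7-diol may undergo glycol cleavage on the oxidant, or the polar triol may be converted slowly because it adsorbs on MnO2. The fallback oxidises while O6 and O13 are still protected and runs from 19 back to 21. Mild acid methanolysis (pyridinium p-toluenesulfonate, MeOH, 0 °C) removes the most accessible silyl group, the allylic secondary one on O7, giving the 7β-alcohol F6. Dess–Martin oxidation gives the 6β,13-bis(triethylsilyl) ether of the target F7. HF·pyridine then gives 21.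

## Further compounds

F1 | step 12 | (5S,6S,7R,10S,13R)-14-bromo-6β,7β,13-tris(triethylsilyloxy)-16-(trimethylsilyloxy)-15-norlabd-8-ene (C13 bears CH2Br, CH2OSiMe3, OSiEt3 and C12) | CC1=C(CC[C@@](CBr)(O[Si](CC)(CC)CC)CO[Si](C)(C)C)[C@@]2(C)CCCC(C)(C)[C@@H]2[C@H](O[Si](CC)(CC)CC)[C@@H]1O[Si](CC)(CC)CC
F2 | step 12 | (5S,6S,7R,10S,13R)-14-bromo-6β,7β,13-tris(triethylsilyloxy)-15-norlabd-8-en-16-ol | CC1=C(CC[C@@](CBr)(O[Si](CC)(CC)CC)CO)[C@@]2(C)CCCC(C)(C)[C@@H]2[C@H](O[Si](CC)(CC)CC)[C@@H]1O[Si](CC)(CC)CC
F3 | step 1 | 9(11)-dehydrosclareolide (butenolide, C9=C11) | C[C@]12CCCC(C)(C)[C@@H]1CC[C@@]1(C)OC(=O)C=C12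
F4 | step 8 | (5S,6R,10S)-6α-acetoxy-12-[3-(triethylsilyloxy)oxetan-3-yl]-13,14,15,16-tetranorlabd-8-en-7-one | CC1=C(CCC2(O[Si](CC)(CC)CC)COC2)[C@@]2(C)CCCC(C)(C)[C@@H]2[C@@H](OC(C)=O)C1=O
F5 | step 8 | (5S,6R,7R,10S)-12-[3-(triethylsilyloxy)oxetan-3-yl]-13,14,15,16-tetranorlabd-8-ene-6α,7β-diol | CC1=C(CCC2(O[Si](CC)(CC)CC)COC2)[C@@]2(C)CCCC(C)(C)[C@@H]2[C@@H](O)[C@@H]1O
F6 | step 14 | (5S,6S,7R,10S,13S)-7β-hydroxy-6β,13-bis(triethylsilyloxy)labd-8-en-15,16-olide | CC1=C(CC[C@@]2(O[Si](CC)(CC)CC)COC(=O)C2)[C@@]2(C)CCCC(C)(C)[C@@H]2[C@H](O[Si](CC)(CC)CC)[C@@H]1O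
F7 | step 14 | (5S,6S,10S,13S)-7-oxo-6β,13-bis(triethylsilyloxy)labd-8-en-15,16-olide | CC1=C(CC[C@@]2(O[Si](CC)(CC)CC)COC(=O)C2)[C@@]2(C)CCCC(C)(C)[C@@H]2[C@H](O[Si](CC)(CC)CC)C1=O
A1 | alternative 1 | (5E,9E)-farnesylacetone, (5E,9E)-6,10,14-trimethylpentadeca-5,9,13-trien-2-one | CC(=O)CC/C=C(C)/CC/C=C(C)/CCC=C(C)C
A2 | alternative 1 | sclareol oxide, 8α,13-epoxy-14,15-dinorlabd-12-ene | CC1=CC[C@@H]2[C@@]3(C)CCCC(C)(C)[C@@H]3CC[C@@]2(C)O1
A3 | alternative 2 | 2,6-dimethyl-1,4-benzoquinone | CC1=CC(=O)C=C(C)C1=O
A4 | alternative 2 | 4-methylpenta-1,3-diene | CC(C)=CC=C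
A5 | alternative 2 | cis-fused 2,5,5,8a-tetramethyl-4a,5,8,8a-tetrahydronaphthalene-1,4-dione (ring-fusion H and CH3 cis) | CC1=CC(=O)[C@@H]2C(C)(C)C=CC[C@]2(C)C1=O
A6 | alternative 3 | 6-[4-(methoxymethoxy)-3-oxobutyl]-2,2,6-trimethylcyclohexan-1-one (single enantiomer at the quaternary carbon) | COCOCC(=O)CC[C@@]1(C)CCCC(C)(C)C1=O
A7 | alternative 3 | 1-(methoxymethoxy)-4a,8,8-trimethyl-4,4a,5,6,7,8-hexahydronaphthalen-2(3H)-one | O=C1CC[C@@]2(C)CCCC(C)(C)C2=C1OCOC
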